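**Plan**

1. Numbering used below (labdane): decalin C1–C10, C11–C12 ethylene link, C13–C16 butenolide, C17 formyl carbon, C18/C19 the two CH2OH carbons, C20 angular methyl.
2. Cuts, in retrosynthetic order: C12–C13 (butenolide attached last); one C4–CH2OH bond (reductive hydroxymethylation of a C3=C4 ester); ring bonds C1–C2 and C5–C10 together in one intramolecular Diels–Alder step; C3–C4 (Stille vinylation of an alkyne-derived stannane); C7–C8 (lactone alkylation); C9–C10 (asymmetric conjugate addition).
3. Feature that allows the key event: C4 carries two identical CH2OH groups and is no stereocentre, so it can be an sp2, ester-bearing diene carbon. Ring A (C1, C2, C3, C4, C5, C10) is then the cyclohexene from diene C2=C3–C4=C5 and the isopropenyl unit C10(C20)=C1 on C9, and ring B (C5–C10) closes through the tether C6–C9.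
4. Forward: a δ-lactone (C17, C8, C9, C11, C12, O) serves as a temporary ring to set C9 and then C8, and is opened to the acyclic triene. Rings A and B close together, C4 is completed, the butenolide ring comes last, and the C17 acetal and diol acetonide fall in the final step.
5. Stereochemistry: C9 from the (R)-BINAP/Rh conjugate addition; C8 from trans alkylation of the lactone (it is also the thermodynamic, equatorial-CHO epimer); C5 and C10 from the chair, tether-exo Diels–Alder transition state steered by C8 and C9.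

Key step: step 9

Remark: C4 in 17 and the sulfur-bearing carbon in 24 and 25 are formed as epimer mixtures and are destroyed later, so they carry no stereo label in the SMILES.

**Route**

Step 1
Reactants: 1 5,6-dihydro-2H-pyran-2-one; 2 4,4,5,5-tetramethyl-2-(prop-1-en-2-yl)-1,3,2-dioxaborolane
Product: 3 (4R)-4-(prop-1-en-2-yl)oxan-2-one
Conditions: [RhCl(cod)]2 (cat.), (R)-BINAP (cat.), Et3N, 1,4-dioxane/H2O (10:1), 60 °C
Reagents that add atoms: none
Why: Rhodium-catalysed asymmetric conjugate addition of an alkenylboronate to an s-trans unsaturated lactone (Hayashi–Miyaura reaction), in which the (R)-BINAP–Rh–isopropenyl species should add to the same enantioface as in the well-studied aryl and alkenyl additions to cyclic enones (mirror image of the (S)-BINAP sense), setting C9 as (4R) while water protonates the rhodium enolate.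

Step 2
Reactants: 3 (4R)-4-(prop-1-en-2-yl)oxan-2-one; 4 (4-iodobut-1-yn-1-yl)trimethylsilane
Product: 6 (3S,4R)-4-(prop-1-en-2-yl)-3-[4-(trimethylsilyl)but-3-yn-1-yl]oxan-2-one, via lithium lactone enolate 5 (not isolated)
Conditions: LiN(iPr)2, THF, −78 °C; then 4, HMPA, −78 → −30 °C
Reagents that add atoms: none
Why: Lactone enolate alkylation (SN2) in which the electrophile approaches the planar enolate anti to the adjacent isopropenyl group, so that C8 is set trans to C9 (3S), the relative configuration of the target.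

Step 3
Reactants: 6 (3S,4R)-4-(prop-1-en-2-yl)-3-[4-(trimethylsilyl)but-3-yn-1-yl]oxan-2-one
Product: 7 (2S,3R)-3-(2-hydroxyethyl)-N-methoxy-N,4-dimethyl-2-[4-(trimethylsilyl)but-3-yn-1-yl]pent-4-enamide
Conditions: MeNHOMe, AlMe3, CH2Cl2, 0 °C → rt; aq. KNaC4H4O6 work-up
Reagents that add atoms: N,O-dimethylhydroxylamine CNOC
Why: Aluminium amide aminolysis of a lactone to the N-methoxy-N-methyl amide, which frees the C12 hydroxyl and keeps C17 at a level that one hydride equivalent will take to the aldehyde, no stereocentre being touched.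

Step 4
Reactants: 7 (2S,3R)-3-(2-hydroxyethyl)-N-methoxy-N,4-dimethyl-2-[4-(trimethylsilyl)but-3-yn-1-yl]pent-4-enamide
Product: 8 (2S,3R)-3-(2-chloroethyl)-N-methoxy-N,4-dimethyl-2-[4-(trimethylsilyl)but-3-yn-1-yl]pent-4-enamide
Conditions: PPh3, CCl4, CH2Cl2, 0 °C → rt
Reagents that add atoms: tetrachloromethane ClC(Cl)(Cl)Cl
Why: Appel chlorination (SN2 at the primary carbon) turns C12–OH into a chloride that is inert to the organometallic, thermal and hydride steps ahead and serves as the electrophile in step 14.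

Step 5
Reactants: 8 (2S,3R)-3-(2-chloroethyl)-N-methoxy-N,4-dimethyl-2-[4-(trimethylsilyl)but-3-yn-1-yl]pent-4-enamide
Product: 9 (2S,3R)-3-(2-chloroethyl)-4-methyl-2-[4-(trimethylsilyl)but-3-yn-1-yl]pent-4-enal
Conditions: iBu2AlH, THF, −78 °C; aq. KNaC4H4O6 work-up
Reagents that add atoms: none
Why: Hydride reduction of an N-methoxy-N-methyl amide stops at the chelated tetrahedral intermediate, which gives the aldehyde only on work-up, and the cold, neutral work-up should leave the α-stereocentre C8 intact.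

Step 6
Reactants: 9 (2S,3R)-3-(2-chloroethyl)-4-methyl-2-[4-(trimethylsilyl)but-3-yn-1-yl]pent-4-enal
Product: 10 [(5S,6R)-6-(2-chloroethyl)-5-(dimethoxymethyl)-7-methyloct-7-en-1-yn-1-yl]trimethylsilane
Conditions: HC(OMe)3, MeOH, PPTS (cat.), rt
Reagents that add atoms: trimethyl orthoformate COC(OC)OC; methanol CO
Why: Acid-catalysed acetalization with the orthoformate as water scavenger masks C17 as a dimethyl acetal that tolerates every later basic, organometallic, thermal and hydride step.

Step 7
Reactants: 10 [(5S,6R)-6-(2-chloroethyl)-5-(dimethoxymethyl)-7-methyloct-7-en-1-yn-1-yl]trimethylsilane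
Product: 12 methyl (6S,7R)-7-(2-chloroethyl)-6-(dimethoxymethyl)-8-methylnon-8-en-2-ynoate, via lithium acetylide 11 (not isolated)
Conditions: MeLi·LiBr, Et2O, 0 °C → rt; then ClCO2Me, −78 → 0 °C
Reagents that add atoms: methyl chloroformate COC(=O)Cl
Why: Desilylative metalation of the alkynylsilane by methyllithium followed by C-acylation of the lithium acetylide with the chloroformate gives the 2-alkynoate.

Step 8
Reactants: 12 methyl (6S,7R)-7-(2-chloroethyl)-6-(dimethoxymethyl)-8-methylnon-8-en-2-ynoate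
Product: 14 methyl (2Z,6S,7R)-7-(2-chloroethyl)-6-(dimethoxymethyl)-2-ethenyl-8-methylnona-2,8-dienoate, via α-stannyl enoate 13 (not isolated)
Conditions: Bu3SnH, Pd(PPh3)4 (cat.), THF, 0 °C → rt; then CH2=CHBr, CuI (cat.), CsF, DMF, 45 °C
Reagents that add atoms: bromoethene C=CBr
Why: Palladium-catalysed syn-hydrostannation of a 2-alkynoate puts tin on the α-carbon C4 and hydrogen on C5, and the copper/fluoride-assisted Stille coupling with vinyl bromide proceeds with retention, so that C6 ends cis to the ester and trans to the new vinyl group, the diene geometry that step 9 needs.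

Step 9
Reactants: 14 methyl (2Z,6S,7R)-7-(2-chloroethyl)-6-(dimethoxymethyl)-2-ethenyl-8-methylnona-2,8-dienoate
Product: 15 methyl (4aS,5R,6S,8aS)-5-(2-chloroethyl)-6-(dimethoxymethyl)-4a-methyl-3,4,4a,5,6,7,8,8a-octahydronaphthalene-1-carboxylate
Conditions: toluene (0.01 M), 2,6-di-tert-butyl-4-methylphenol (cat.), 170 °C, sealed tube
Reagents that add atoms: none
Why: Thermal, concerted but asynchronous [4+2] cycloaddition between the ester-bearing diene C2=C3–C4=C5 and the isopropenyl alkene C10=C1, the closest known reaction type being the type 1 intramolecular Diels–Alder reaction of 1,3,9-decatrienes with an unactivated 1,1-disubstituted dienophile, which gives trans-octalins with an angular methyl group. Ring A is closed as the new cyclohexene by the two new bonds C1–C2 and C5–C10, and ring B is closed through C5–C10 by the four-carbon tether C6–C9 in the fused mode with a chair-like tether. C5 and C10 are set together: the tether-exo (methyl-endo) chair transition state gives the trans ring fusion, and the face is fixed by the existing centres, because only one chair has both the C8 acetal and the C9 chloroethyl group equatorial, with C9–H eclipsing the dienophile and the C9 chain anti to the forming C5–C10 bond. The step needs trans over cis ring fusion and one π-face: the (Z)-diene geometry (C6 trans to the vinyl group) allows the trans mode and excludes a 1,5-hydrogen shift, the C4 ester, which is cis to C6, should penalise the folded tether-endo (cis) transition state by 1,3-allylic strain, and the trans-diequatorial C8/C9 pair penalises the other face. The diene ester lowers the diene LUMO enough for a neutral alkene to react on heating without a Lewis acid, which the acetal and the cation-prone isopropenyl group would not tolerate.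

Step 10
Reactants: 15 methyl (4aS,5R,6S,8aS)-5-(2-chloroethyl)-6-(dimethoxymethyl)-4a-methyl-3,4,4a,5,6,7,8,8a-octahydronaphthalene-1-carboxylate
Product: 17 methyl (4aS,5R,6S,8aS)-5-(2-chloroethyl)-6-(dimethoxymethyl)-1-(hydroxymethyl)-4a-methyldecahydronaphthalene-1-carboxylate (C1 epimers), via lithium ester enolate 16 (not isolated)
Conditions: Li[HB(sBu)3], THF, −78 °C; then CH2O (monomeric, in THF), −78 → −20 °C; H2O
Reagents that add atoms: formaldehyde C=O
Why: 1,4-Reduction of the enoate by the hindered trialkylborohydride gives the C4 ester enolate regiospecifically and its aldol addition to monomeric formaldehyde (reductive aldol reaction) builds the quaternary C4, whose configuration is of no consequence because both carbon substituents become CH2OH.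

Step 11
Reactants: 17 methyl (4aS,5R,6S,8aS)-5-(2-chloroethyl)-6-(dimethoxymethyl)-1-(hydroxymethyl)-4a-methyldecahydronaphthalene-1-carboxylate
Product: 18 [(4aS,5R,6S,8aS)-5-(2-chloroethyl)-6-(dimethoxymethyl)-4a-methyloctahydronaphthalene-1,1(2H)-diyl]dimethanol
Conditions: iBu2AlH (excess), CH2Cl2, −78 → 0 °C; aq. KNaC4H4O6 work-up
Reagents that add atoms: none
Why: Ester reduction by iBu2AlH gives the second CH2OH group, making C4 non-stereogenic, while the primary chloride and the acetal are not attacked.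

Step 12
Reactants: 18 [(4aS,5R,6S,8aS)-5-(2-chloroethyl)-6-(dimethoxymethyl)-4a-methyloctahydronaphthalene-1,1(2H)-diyl]dimethanol
Product: 19 (4a'S,5'R,6'S,8a'S)-5'-(2-chloroethyl)-6'-(dimethoxymethyl)-2,2,4a'-trimethyloctahydro-2'H-spiro[[1,3]dioxane-5,1'-naphthalene]
Conditions: Me2C(OMe)2, PPTS (cat.), CH2Cl2, rt
Reagents that add atoms: 2,2-dimethoxypropane COC(C)(C)OC
Why: Transacetalization of the 2,2-disubstituted propane-1,3-diol unit to the six-membered acetonide removes the two acidic hydroxyl groups before the enolate alkylation.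

Step 13
Reactants: 20 3-bromooxolan-2-one; 21 benzenethiol
Product: 22 3-(phenylsulfanyl)oxolan-2-one (racemic)
Conditions: Et3N, CH2Cl2, 0 °C → rt
Reagents that add atoms: none
Why: SN2 displacement of the α-bromide by the thiolate gives the sulfur-substituted lactone that serves as a butenolide α-anion equivalent, its stereocentre being destroyed in step 15.

Step 14
Reactants: 19 (4a'S,5'R,6'S,8a'S)-5'-(2-chloroethyl)-6'-(dimethoxymethyl)-2,2,4a'-trimethyloctahydro-2'H-spiro[[1,3]dioxane-5,1'-naphthalene]; 22 3-(phenylsulfanyl)oxolan-2-one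
Product: 24 3-{2-[(4a'S,5'R,6'S,8a'S)-6'-(dimethoxymethyl)-2,2,4a'-trimethyloctahydro-2'H-spiro[[1,3]dioxane-5,1'-naphthalen]-5'-yl]ethyl}-3-(phenylsulfanyl)oxolan-2-one (C3 epimers), via sodium lactone enolate 23 (not isolated)
Conditions: 22, NaH, DMF, 0 °C; then 19, NaI (cat.), 60 °C
Reagents that add atoms: none
Why: Alkylation of the soft, sulfur-stabilised lactone enolate by the primary chloride (SN2 with in situ halide exchange) forms the C12–C13 bond, the new C13 centre being formed as a mixture that step 15 erases.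

Step 15
Reactants: 24 3-{2-[(4a'S,5'R,6'S,8a'S)-6'-(dimethoxymethyl)-2,2,4a'-trimethyloctahydro-2'H-spiro[[1,3]dioxane-5,1'-naphthalen]-5'-yl]ethyl}-3-(phenylsulfanyl)oxolan-2-one
Product: 26 3-{2-[(4a'S,5'R,6'S,8a'S)-6'-(dimethoxymethyl)-2,2,4a'-trimethyloctahydro-2'H-spiro[[1,3]dioxane-5,1'-naphthalen]-5'-yl]ethyl}furan-2(5H)-one, via sulfoxide 25 (not isolated)
Conditions: mCPBA (1 equiv), CH2Cl2, −78 → 0 °C; then toluene, 110 °C
Reagents that add atoms: none
Why: Sulfide oxidation and thermal syn-elimination of the sulfoxide (sulfoxide pyrolysis), which in α-sulfinyl-γ-lactones takes a ring hydrogen and so should give the endocyclic butenolide.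

Step 16
Reactants: 26 3-{2-[(4a'S,5'R,6'S,8a'S)-6'-(dimethoxymethyl)-2,2,4a'-trimethyloctahydro-2'H-spiro[[1,3]dioxane-5,1'-naphthalen]-5'-yl]ethyl}furan-2(5H)-one
Product: 27 (1R,2S,4aS,8aS)-5,5-bis(hydroxymethyl)-8a-methyl-1-[2-(2-oxo-2,5-dihydrofuran-3-yl)ethyl]decahydronaphthalene-2-carbaldehyde (target)
Conditions: aq. HCl (1 M)/THF, rt
Reagents that add atoms: water O
Why: Acid hydrolysis of the dimethyl acetal and of the acetonide releases the aldehyde and the diol, and C8 needs no adjustment because the equatorial formyl group, trans to the C9 chain and free of a 1,3-diaxial contact with C20, is the thermodynamic epimer to which any minor C8 epimer would also converge through the enol.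

**Compound list**

1 | 5,6-dihydro-2H-pyran-2-one | O=C1C=CCCO1 | starting material
2 | 4,4,5,5-tetramethyl-2-(prop-1-en-2-yl)-1,3,2-dioxaborolane | CC(=C)B1OC(C)(C)C(C)(C)O1 | starting material
3 | (4R)-4-(prop-1-en-2-yl)oxan-2-one | O=C1C[C@H](C(C)=C)CCO1 | intermediate
4 | (4-iodobut-1-yn-1-yl)trimethylsilane | C[Si](C)(C)C#CCCI | starting material
5 | lithium (4R)-4-(prop-1-en-2-yl)-5,6-dihydro-4H-pyran-2-olate (lithium lactone enolate) | [Li]OC1=C[C@H](C(C)=C)CCO1 | intermediate
6 | (3S,4R)-4-(prop-1-en-2-yl)-3-[4-(trimethylsilyl)but-3-yn-1-yl]oxan-2-one | O=C1[C@@H](CCC#C[Si](C)(C)C)[C@H](C(C)=C)CCO1 | intermediate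
7 | (2S,3R)-3-(2-hydroxyethyl)-N-methoxy-N,4-dimethyl-2-[4-(trimethylsilyl)but-3-yn-1-yl]pent-4-enamide | CON(C)C(=O)[C@@H](CCC#C[Si](C)(C)C)[C@H](C(C)=C)CCO | intermediate
8 | (2S,3R)-3-(2-chloroethyl)-N-methoxy-N,4-dimethyl-2-[4-(trimethylsilyl)but-3-yn-1-yl]pent-4-enamide | CON(C)C(=O)[C@@H](CCC#C[Si](C)(C)C)[C@H](C(C)=C)CCCl | intermediate
9 | (2S,3R)-3-(2-chloroethyl)-4-methyl-2-[4-(trimethylsilyl)but-3-yn-1-yl]pent-4-enal | O=C[C@@H](CCC#C[Si](C)(C)C)[C@H](C(C)=C)CCCl | intermediate
10 | [(5S,6R)-6-(2-chloroethyl)-5-(dimethoxymethyl)-7-methyloct-7-en-1-yn-1-yl]trimethylsilane | COC(OC)[C@@H](CCC#C[Si](C)(C)C)[C@H](C(C)=C)CCCl | intermediate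
11 | [(5S,6R)-6-(2-chloroethyl)-5-(dimethoxymethyl)-7-methyloct-7-en-1-yn-1-yl]lithium (lithium acetylide) | [Li]C#CCC[C@H](C(OC)OC)[C@H](C(C)=C)CCCl | intermediate
12 | methyl (6S,7R)-7-(2-chloroethyl)-6-(dimethoxymethyl)-8-methylnon-8-en-2-ynoate | COC(=O)C#CCC[C@H](C(OC)OC)[C@H](C(C)=C)CCCl | intermediate
13 | methyl (2E,6S,7R)-7-(2-chloroethyl)-6-(dimethoxymethyl)-8-methyl-2-(tributylstannyl)nona-2,8-dienoate (α-stannyl enoate) | COC(=O)/C([Sn](CCCC)(CCCC)CCCC)=C\CC[C@H](C(OC)OC)[C@H](C(C)=C)CCCl | intermediate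
14 | methyl (2Z,6S,7R)-7-(2-chloroethyl)-6-(dimethoxymethyl)-2-ethenyl-8-methylnona-2,8-dienoate | COC(=O)/C(C=C)=C\CC[C@H](C(OC)OC)[C@H](C(C)=C)CCCl | intermediate
15 | methyl (4aS,5R,6S,8aS)-5-(2-chloroethyl)-6-(dimethoxymethyl)-4a-methyl-3,4,4a,5,6,7,8,8a-octahydronaphthalene-1-carboxylate | C[C@@]12CCC=C(C(=O)OC)[C@H]1CC[C@H](C(OC)OC)[C@H]2CCCl | intermediate
16 | lithium ester enolate from 1,4-reduction of 15 (ring-carbon configurations as in 15) | C[C@@]12CCCC(=C(OC)O[Li])[C@H]1CC[C@H](C(OC)OC)[C@H]2CCCl | intermediate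
17 | methyl (4aS,5R,6S,8aS)-5-(2-chloroethyl)-6-(dimethoxymethyl)-1-(hydroxymethyl)-4a-methyldecahydronaphthalene-1-carboxylate (C1 epimers) | C[C@@]12CCCC(CO)(C(=O)OC)[C@H]1CC[C@H](C(OC)OC)[C@H]2CCCl | intermediate
18 | [(4aS,5R,6S,8aS)-5-(2-chloroethyl)-6-(dimethoxymethyl)-4a-methyloctahydronaphthalene-1,1(2H)-diyl]dimethanol | C[C@@]12CCCC(CO)(CO)[C@H]1CC[C@H](C(OC)OC)[C@H]2CCCl | intermediate
19 | (4a'S,5'R,6'S,8a'S)-5'-(2-chloroethyl)-6'-(dimethoxymethyl)-2,2,4a'-trimethyloctahydro-2'H-spiro[[1,3]dioxane-5,1'-naphthalene] | C[C@@]12CCCC3(COC(C)(C)OC3)[C@H]1CC[C@H](C(OC)OC)[C@H]2CCCl | intermediate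
20 | 3-bromooxolan-2-one | O=C1OCCC1Br | starting material
21 | benzenethiol | Sc1ccccc1 | starting material
22 | 3-(phenylsulfanyl)oxolan-2-one (racemic) | O=C1OCCC1Sc1ccccc1 | intermediate
23 | sodium 3-(phenylsulfanyl)-4,5-dihydrofuran-2-olate (sodium lactone enolate) | [Na]OC1=C(Sc2ccccc2)CCO1 | intermediate
24 | 3-{2-[(4a'S,5'R,6'S,8a'S)-6'-(dimethoxymethyl)-2,2,4a'-trimethyloctahydro-2'H-spiro[[1,3]dioxane-5,1'-naphthalen]-5'-yl]ethyl}-3-(phenylsulfanyl)oxolan-2-one (C3 epimers) | C[C@@]12CCCC3(COC(C)(C)OC3)[C@H]1CC[C@H](C(OC)OC)[C@H]2CCC1(Sc2ccccc2)CCOC1=O | intermediate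
25 | 3-(benzenesulfinyl) analogue of 24 (sulfoxide; epimers at carbon and sulfur) | C[C@@]12CCCC3(COC(C)(C)OC3)[C@H]1CC[C@H](C(OC)OC)[C@H]2CCC1(S(=O)c2ccccc2)CCOC1=O | intermediate
26 | 3-{2-[(4a'S,5'R,6'S,8a'S)-6'-(dimethoxymethyl)-2,2,4a'-trimethyloctahydro-2'H-spiro[[1,3]dioxane-5,1'-naphthalen]-5'-yl]ethyl}furan-2(5H)-one | C[C@@]12CCCC3(COC(C)(C)OC3)[C@H]1CC[C@H](C(OC)OC)[C@H]2CCC1=CCOC1=O | intermediate
27 | (1R,2S,4aS,8aS)-5,5-bis(hydroxymethyl)-8a-methyl-1-[2-(2-oxo-2,5-dihydrofuran-3-yl)ethyl]decahydronaphthalene-2-carbaldehyde | C[C@@]12CCCC(CO)(CO)[C@H]1CC[C@H](C=O)[C@H]2CCC1=CCOC1=O | target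

**Count**

Total step count: 16. Longest linear sequence: 15 steps (steps 1–12 and 14–16, from 1 to 27); step 13 is a one-step side branch.

**Steps most likely to fail**

Step 9. The risk is an insufficient preference for the trans ring fusion in the cycloaddition, or dimerisation of the diene ester before it cyclises. The fallback sets out from 10 and comes back at 15; it makes the ring-fusion carbon C5 epimerisable after the cycloaddition. The silyl group is removed (K2CO3, MeOH) to give the terminal alkyne acetal F1. Hydroboration with (C6H11)2BH and NaBO3 oxidation gives the chain aldehyde F2. CH2=CHMgBr gives the allylic alcohol F3, and Dess–Martin periodinane the vinyl ketone F4. tBuMe2SiOSO2CF3/Et3N gives the (Z)-2-silyloxy diene F5, which is cyclised thermally (toluene, 190 °C) to the silyl enol ether adduct F6 whatever its ring-fusion ratio. Bu4NF and then NaOMe/MeOH should equilibrate C5, now α to the C4 ketone, to the more stable trans-fused ketone F7. Kinetic enolisation toward C3 and triflation (KN(SiMe3)2, PhN(SO2CF3)2, −78 °C) give the enol triflate F8, and methoxycarbonylation (Pd(OAc)2, PPh3, CO, MeOH, Et3N) gives 15.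

Step 8. The risk is slow transmetalation of the hindered α-stannyl enoate, which leads to protodestannylation and to loss of the labile diene during a long coupling. The fallback sets out from 12 and comes back at 14; it reverses the roles of the partners. The hydrostannation is run alone and 13 is isolated. Iododestannylation with retention (I2, CH2Cl2, 0 °C) gives the α-iodo enoate F9. A Suzuki–Miyaura coupling with CH2=CHBF3K (PdCl2(dppf), Cs2CO3, THF/H2O, 60 °C), in which the enoate is the electrophile, gives 14.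

Step 10. The risk is competing 1,2-reduction, or protonation of the hindered C4 enolate before it is trapped by formaldehyde. The fallback sets out from 15 and comes back at 18; it replaces low-temperature enolate trapping by a base-driven hydroxymethylation. Hydrogenation of the only C=C bond (H2, Pd/C, EtOAc) gives the saturated C4 ester F10 as C4 epimers. Partial reduction (iBu2AlH, toluene, −78 °C) gives the C4 aldehyde F11. Aqueous CH2O and KOH in EtOH then effect α-hydroxymethylation and crossed Cannizzaro reduction in one operation to give 18.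

**Further compounds**

F1 | step 9 | terminal alkyne acetal, (3R,4S)-3-(2-chloroethyl)-4-(dimethoxymethyl)-2-methyloct-1-en-7-yne | C#CCC[C@H](C(OC)OC)[C@H](C(C)=C)CCCl
F2 | step 9 | chain aldehyde, (5S,6R)-6-(2-chloroethyl)-5-(dimethoxymethyl)-7-methyloct-7-enal | O=CCCC[C@H](C(OC)OC)[C@H](C(C)=C)CCCl
F3 | step 9 | allylic alcohol, (7S,8R)-8-(2-chloroethyl)-7-(dimethoxymethyl)-9-methyldeca-1,9-dien-3-ol (C3 epimers) | C=CC(O)CCC[C@H](C(OC)OC)[C@H](C(C)=C)CCCl
F4 | step 9 | vinyl ketone, (7S,8R)-8-(2-chloroethyl)-7-(dimethoxymethyl)-9-methyldeca-1,9-dien-3-one | C=CC(=O)CCC[C@H](C(OC)OC)[C@H](C(C)=C)CCCl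
F5 | step 9 | (Z)-2-silyloxy diene, tert-butyl{[(3Z,7S,8R)-8-(2-chloroethyl)-7-(dimethoxymethyl)-9-methyldeca-1,3,9-trien-3-yl]oxy}dimethylsilane | C=C/C(O[Si](C)(C)C(C)(C)C)=C/CC[C@H](C(OC)OC)[C@H](C(C)=C)CCCl
F6 | step 9 | silyl enol ether adduct, 1-(tert-butyldimethylsilyloxy) analogue of 15 (ring-fusion epimers at C8a) | C[C@@]12CCC=C(O[Si](C)(C)C(C)(C)C)C1CC[C@H](C(OC)OC)[C@H]2CCCl
F7 | step 9 | trans-fused ketone, (4aS,5R,6S,8aS)-5-(2-chloroethyl)-6-(dimethoxymethyl)-4a-methyloctahydronaphthalen-1(2H)-one | C[C@@]12CCCC(=O)[C@H]1CC[C@H](C(OC)OC)[C@H]2CCCl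
F8 | step 9 | enol triflate, (4aS,5R,6S,8aS)-5-(2-chloroethyl)-6-(dimethoxymethyl)-4a-methyl-3,4,4a,5,6,7,8,8a-octahydronaphthalen-1-yl trifluoromethanesulfonate | C[C@@]12CCC=C(OS(=O)(=O)C(F)(F)F)[C@H]1CC[C@H](C(OC)OC)[C@H]2CCCl
F9 | step 8 | α-iodo enoate, methyl (2E,6S,7R)-7-(2-chloroethyl)-6-(dimethoxymethyl)-2-iodo-8-methylnona-2,8-dienoate | COC(=O)/C(I)=C\CC[C@H](C(OC)OC)[C@H](C(C)=C)CCCl
F10 | step 10 | saturated C4 ester, 1,2-dihydro derivative of 15 (C1 epimers; other centres as in 15) | C[C@@]12CCCC(C(=O)OC)[C@H]1CC[C@H](C(OC)OC)[C@H]2CCCl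
F11 | step 10 | C4 aldehyde, 1-formyl analogue of F10 (C1 epimers; other centres as in 15) | C[C@@]12CCCC(C=O)[C@H]1CC[C@H](C(OC)OC)[C@H]2CCCl
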